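The constants of the candidate steps were unknown when the meeting sat, so it started from the charges and the earlier runs.

common to all: left-handed substrate 0.10 M; right-handed substrate 0.10 M; precatalyst 6.1 mol%; impurity 3.2 mM
- Sunday's: partner 0.73 equiv; run made earlier
- Saturday's: partner 1.7 equiv; run made earlier
- Tuesday's: partner 2.5 equiv; run made earlier
- larch: partner 1.00 equiv; time 15 h
- elm: partner 3.00 equiv; time 15 h

- Sunday's (time / h: right-handed substrate / %, left-handed substrate / %, left-handed product / %): 3.00: 49.9, 50.9, 0.4; 6.00: 49.0, 48.7, 0.5; 10.0: 49.9, 48.4, 2.7; 12.0: 50.1, 48.9, 3.6; 15.0: 45.6, 44.6, 3.6
- Saturday's (time / h: right-handed substrate / %, left-handed substrate / %, left-handed product / %): 1.33: 49.8, 47.2, 1.4; 2.50: 47.9, 47.0, 1.8; 4.00: 48.5, 45.6, 4.5; 8.00: 47.0, 39.7, 9.0; 15.0: 41.3, 31.3, 17.5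
- Tuesday's (time / h: right-handed substrate / %, left-handed substrate / %, left-handed product / %): 3.00: 46.8, 43.9, 5.2; 6.00: 44.5, 39.3, 11.5; 10.0: 39.2, 30.2, 17.7; 12.0: 37.2, 29.4, 22.7; 15.0: 33.0, 22.9, 25.4

(standard deviation of a reading: 1 percentage point)

- free catalyst is single-handed; left-handed substrate and right-handed substrate are mirror images of each other, charged as a racemate, each of them at the stated concentration
- the numbers in the tables scatter by 1 percentage point (one standard deviation)
- candidate steps: partner + free catalyst + left-handed substrate -> free catalyst + left-handed product; 2 free catalyst -> spent catalyst A; partner + free catalyst + right-handed substrate -> free catalyst + right-handed product; free catalyst + impurity -> spent catalyst B; partner + precatalyst -> free catalyst + spent reagent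
- an excess is the difference of the two amounts in percent of their sum
- an excess is below zero if the other one leads

- the winner by excess of right-handed substrate over left-handed substrate among what is left of the two; "neither" if no more than 2 percentage points parts them (larch / elm / neither)
- excess of right-handed substrate over left-handed substrate among what is left of the two at the end, larch
- excess of right-handed substrate over left-handed substrate among what is left of the two at the end, elm

As minute-taker I give my own reckoning first: I wrote the balance of the reagent charged in the smaller amount. c(impurity) is 3.2 mM against 6.10 mM of catalyst held as precatalyst, so impurity, the limiting reagent of its step, can take a share of 52.5% of the catalyst into spent catalyst B. I argued that impurity takes released catalyst first, and noted that Sunday's left-handed product, 0.5% after 6.00 h, lies within a scatter of 1 percentage point of zero. I called the hours until released catalyst has paid the impurity the dead time, and took it as inversely proportional to the equivalents of partner, scaled from Sunday's run. That gives 4.38 h for larch and, for elm, 1.46 h.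

Beyond the dead time I let ln(charged/left) of left-handed substrate grow with partner and with working hours, scaled from Tuesday's end reading. This gives 0.250 for larch and 0.958 for elm. Tuesday's end readings also give a selectivity factor of 1.88. My excesses are therefore 5.85% for larch and 22.0% for elm.

The forecaster, working from the same runs, wrote: “Low partner therefore gives disproportionately little turnover.” The forecast entered 5% for larch and 21% for elm, with elm the winner. My figures differ from these but name the same winner.

The flask gives 4.65% for larch and 24.1% for elm, so elm wins.

    partner + free catalyst + left-handed substrate → free catalyst + left-handed product (k = 2.30 /M²/min)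
    2 free catalyst → spent catalyst A (k = 0.130 /M/min)
    partner + free catalyst + right-handed substrate → free catalyst + right-handed product (k = 1.10 /M²/min)
    free catalyst + impurity → spent catalyst B (k = 8.00 /M/min)
    partner + precatalyst → free catalyst + spent reagent (k = 0.0250 /M/min)

After 7.50 h elm keeps 0.205% of its impurity against a dead time of 1.46 h, and larch keeps 9.29% against a dead time of 4.38 h. The neighbouring flask is elm read at 10 h. Its dead time stays 1.46 h, so ln(charged/left) becomes 0.604 and my excess 14.0%. That flask holds 26.2% left-handed substrate, counted on both substrates charged, and its excess is 16.7%.

The numbers in the tables stem from a simulated flask with constants of no real substance, noise included.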